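In isobenzofuran numbering, ring A of the target carries at C6 a methyl and a homoprenyl group beside the arm-bearing C7, which is the carbon pattern of myrcene once its 1,1-disubstituted alkene has become a tertiary radical. Everything therefore rests on the C5–C6 disconnection. In one operation, hydrogen-atom transfer to the C6 methylene and 6-endo addition of the C6 radical to C5 of a 2-sulfonyl diene on ring B should close ring A, create the quaternary centre and leave a C4 sulfone as a masked carbonyl. The precursor is a 2,5-dihydrofuran (ring B) with 1-(phenylsulfonyl)vinyl at C3a and, at C7a, the C7 methine bearing a tert-butyl acetate arm and the myrcene-derived methylene unit.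

Key step: step 17

Remark: isobenzofuran numbering is kept for all intermediates (C1 bears the oxopropyl chain, O2, C3, C3a=C7a, C4 carbinol, C5, C6, C7); ring A is the carbocycle, ring B the dihydrofuran.
Remark: C1 is set by reagent control (steps 12 and 13) because induction from C7 across the sp2 carbon C7a cannot be relied on in the allenylation; the C4 sulfone centre of 25 is left as a mixture because it becomes sp2 in step 18.

Step 1
Reactants: 1 myrcene (7-methyl-3-methylideneocta-1,6-diene)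
Product: 3 7-methyl-3-methylideneoct-6-en-1-ol, via trialkylborane 2 (not isolated)
Conditions: BH3·THF, 2-methylbut-2-ene, THF, 0 °C; then 1, 0 °C; then NaOH, H2O2, 0 °C → rt
Reagents that add atoms: hydrogen peroxide, OO
Why: Brown hydroboration–oxidation with the bulky disiamylborane should pick the monosubstituted vinyl terminus of the diene over the 1,1-disubstituted and trisubstituted alkenes and place oxygen on the terminal carbon (anti-Markovnikov).

Step 2
Reactants: 3 7-methyl-3-methylideneoct-6-en-1-ol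
Product: 5 7-methyl-3-methylideneoct-6-enoic acid, via 7-methyl-3-methylideneoct-6-enal 4 (not isolated)
Conditions: TEMPO (cat.), PhI(OAc)2, MeCN/H2O, rt
Reagents that add atoms: water, O
Why: Oxoammonium (TEMPO) oxidation with PhI(OAc)2 as terminal oxidant takes the primary alcohol through the aldehyde hydrate to the acid under near-neutral conditions that should leave both alkenes in place and unconjugated.

Step 3
Reactants: 5 7-methyl-3-methylideneoct-6-enoic acid; 6 (4R)-4-benzyl-1,3-oxazolidin-2-one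
Product: 8 (4R)-4-benzyl-3-(7-methyl-3-methylideneoct-6-enoyl)-1,3-oxazolidin-2-one, via mixed pivalic anhydride 7 (not isolated)
Conditions: t-BuCOCl, Et3N, THF, −20 °C; then 6, LiCl, −20 °C → rt
Reagents that add atoms: none
Why: N-Acylation of the auxiliary through the mixed pivalic anhydride with LiCl/Et3N activation needs no strong base, so the β,γ-unsaturated acyl group should not slip into conjugation.

Step 4
Reactants: 8 (4R)-4-benzyl-3-(7-methyl-3-methylideneoct-6-enoyl)-1,3-oxazolidin-2-one; 9 tert-butyl bromoacetate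
Product: 10 tert-butyl (3R)-3-[(4R)-4-benzyl-2-oxo-1,3-oxazolidine-3-carbonyl]-8-methyl-4-methylidenenon-7-enoate
Conditions: NaN(SiMe3)2, THF, −78 °C; then 9, −78 → −45 °C
Reagents that add atoms: none
Why: Evans asymmetric alkylation, in which the chelated Z-sodium enolate is alkylated at its α-carbon (future C7) on the face away from the benzyl group of the (R)-auxiliary, which sets C7 as required, while the reactive α-halo ester attacks the α- and not the γ-terminus of the dienolate.

Step 5
Reactants: 10 tert-butyl (3R)-3-[(4R)-4-benzyl-2-oxo-1,3-oxazolidine-3-carbonyl]-8-methyl-4-methylidenenon-7-enoate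
Product: 11 tert-butyl (3R)-3-(hydroxymethyl)-8-methyl-4-methylidenenon-7-enoate
Conditions: NaBH4, THF/H2O, 0 °C → rt
Reagents that add atoms: none
Why: Reductive cleavage of the N-acyl oxazolidinone by borohydride should release the primary alcohol (future C7a) and the recoverable auxiliary, while the hindered tert-butyl ester resists both hydride and lactonisation in the cold and C7 is never enolised.

Step 6
Reactants: 11 tert-butyl (3R)-3-(hydroxymethyl)-8-methyl-4-methylidenenon-7-enoate
Product: 12 tert-butyl (3R)-3-formyl-8-methyl-4-methylidenenon-7-enoate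
Conditions: Dess–Martin periodinane, pyridine, CH2Cl2, 0 °C; used at once
Reagents that add atoms: none
Why: Buffered Dess–Martin oxidation is fast and neither acidic nor basic, which matters because the C7 hydrogen of this aldehyde is both α to the carbonyl and allylic and would otherwise epimerise or move the alkene into conjugation.

Step 7
Reactants: 12 tert-butyl (3R)-3-formyl-8-methyl-4-methylidenenon-7-enoate
Product: 13 tert-butyl (3R)-3-ethynyl-8-methyl-4-methylidenenon-7-enoate
Conditions: Me3SiCHN2, n-BuLi, THF, −78 °C; then 12, −78 → 0 °C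
Reagents that add atoms: (trimethylsilyl)diazomethane, C[Si](C)(C)C=[N+]=[N-]
Why: Colvin rearrangement, in which lithiated (trimethylsilyl)diazomethane should add to the aldehyde at −78 °C faster than it deprotonates C7, and Peterson-type loss of silanolate, loss of N2 and a 1,2-hydrogen shift in the alkylidene carbene give the terminal alkyne (C7a≡C3a) without touching the tert-butyl ester.

Step 8
Reactants: 13 tert-butyl (3R)-3-ethynyl-8-methyl-4-methylidenenon-7-enoate
Product: 14 tert-butyl (3R)-3-(3-hydroxyprop-1-yn-1-yl)-8-methyl-4-methylidenenon-7-enoate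
Conditions: i-PrMgCl·LiCl, THF, 0 °C → rt; then (CH2O)n, rt → 40 °C
Reagents that add atoms: formaldehyde (as paraformaldehyde), C=O
Why: Deprotonation of the terminal alkyne by the Grignard reagent should be faster than attack on the hindered tert-butyl ester, and the alkynylmagnesium species adds to formaldehyde to bring in C3 as a propargylic alcohol.

Step 9
Reactants: 14 tert-butyl (3R)-3-(3-hydroxyprop-1-yn-1-yl)-8-methyl-4-methylidenenon-7-enoate
Product: 15 tert-butyl (3R)-3-(3-bromoprop-1-yn-1-yl)-8-methyl-4-methylidenenon-7-enoate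
Conditions: CBr4, PPh3, CH2Cl2, 0 °C
Reagents that add atoms: carbon tetrabromide, BrC(Br)(Br)Br
Why: Appel bromination converts the primary propargylic alcohol into the bromide under neutral conditions that the ester and the skipped enyne tolerate.

Step 10
Reactants: 16 ethyl 2-(2-methyl-1,3-dioxolan-2-yl)acetate (the commercial ethylene ketal of ethyl acetoacetate)
Product: 17 2-(2-methyl-1,3-dioxolan-2-yl)acetaldehyde
Conditions: iBu2AlH, CH2Cl2, −78 °C
Reagents that add atoms: none
Why: Partial ester reduction with diisobutylaluminium hydride at −78 °C stops at the aluminium hemiacetal, which gives the aldehyde on work-up, and the ketal is inert to hydride.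

Step 11
Reactants: 15 tert-butyl (3R)-3-(3-bromoprop-1-yn-1-yl)-8-methyl-4-methylidenenon-7-enoate; 17 2-(2-methyl-1,3-dioxolan-2-yl)acetaldehyde
Product: 18 tert-butyl (3R)-3-[4-hydroxy-5-(2-methyl-1,3-dioxolan-2-yl)penta-1,2-dien-3-yl]-8-methyl-4-methylidenenon-7-enoate (both epimers at the carbinol carbon, the future C1)
Conditions: In powder, THF/H2O, rt
Reagents that add atoms: none
Why: Indium-mediated Barbier reaction, in which the γ-substituted propargylindium species adds to the aldehyde through its γ-carbon (SE2′) to give the α-allenyl carbinol and thus the C1–C7a bond in the presence of ester and ketal, the carbinol configuration being left open for correction in steps 12 and 13.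

Step 12
Reactants: 18 tert-butyl (3R)-3-[4-hydroxy-5-(2-methyl-1,3-dioxolan-2-yl)penta-1,2-dien-3-yl]-8-methyl-4-methylidenenon-7-enoate
Product: 19 tert-butyl (3R)-8-methyl-3-[5-(2-methyl-1,3-dioxolan-2-yl)-4-oxopenta-1,2-dien-3-yl]-4-methylidenenon-7-enoate
Conditions: Dess–Martin periodinane, pyridine, CH2Cl2, 0 °C
Reagents that add atoms: none
Why: Dess–Martin oxidation of the α-allenyl carbinol to the allenyl ketone erases the uncontrolled carbinol centre under neutral conditions that should not isomerise the allene.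

Step 13
Reactants: 19 tert-butyl (3R)-8-methyl-3-[5-(2-methyl-1,3-dioxolan-2-yl)-4-oxopenta-1,2-dien-3-yl]-4-methylidenenon-7-enoate
Product: 20 tert-butyl (3R)-3-[(4S)-4-hydroxy-5-(2-methyl-1,3-dioxolan-2-yl)penta-1,2-dien-3-yl]-8-methyl-4-methylidenenon-7-enoate
Conditions: (R)-Me-CBS oxazaborolidine [(R)-1-methyl-3,3-diphenyltetrahydro-1H,3H-pyrrolo[1,2-c][1,3,2]oxazaborole] (cat.), catecholborane, toluene, −78 °C
Reagents that add atoms: none
Why: Corey–Bakshi–Shibata reduction, in which the (R)-oxazaborolidine places the branched allenyl group in the large and the CH2 group in the small position and should deliver hydride to give the S carbinol (future C1) by reagent control, independent of C7.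

Step 14
Reactants: 20 tert-butyl (3R)-3-[(4S)-4-hydroxy-5-(2-methyl-1,3-dioxolan-2-yl)penta-1,2-dien-3-yl]-8-methyl-4-methylidenenon-7-enoate
Product: 21 tert-butyl (3R)-3-[(2S)-4-iodo-2-[(2-methyl-1,3-dioxolan-2-yl)methyl]-2,5-dihydrofuran-3-yl]-8-methyl-4-methylidenenon-7-enoate
Conditions: N-iodosuccinimide, CH2Cl2, −20 → 0 °C, dark
Reagents that add atoms: N-iodosuccinimide, O=C1CCC(=O)N1I
Why: Electrophilic 5-endo iodocyclisation of the α-allenol, in which the hydroxyl attacks the iodonium-activated CH2 terminus (C3) so that ring B closes with iodine on C3a and the C3a=C7a alkene in place, C1 being a spectator and the low temperature and single equivalent of iodine source keeping the ester-flanked alkenes out.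

Step 15
Reactants: 22 phenyl vinyl sulfone
Product: 23 tributyl[1-(phenylsulfonyl)ethenyl]stannane
Conditions: MeLi, THF, −95 °C; then Bu3SnCl, −95 → −78 °C
Reagents that add atoms: tributyltin chloride, CCCC[Sn](Cl)(CCCC)CCCC
Why: α-Lithiation of the vinyl sulfone (the sulfonyl group acidifies the α-vinyl hydrogen and the very low temperature suppresses conjugate addition) followed by stannylation of the vinyllithium gives the α-stannyl vinyl sulfone.

Step 16
Reactants: 21 tert-butyl (3R)-3-[(2S)-4-iodo-2-[(2-methyl-1,3-dioxolan-2-yl)methyl]-2,5-dihydrofuran-3-yl]-8-methyl-4-methylidenenon-7-enoate; 23 tributyl[1-(phenylsulfonyl)ethenyl]stannane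
Product: 24 tert-butyl (3R)-8-methyl-3-[(2S)-2-[(2-methyl-1,3-dioxolan-2-yl)methyl]-4-[1-(phenylsulfonyl)ethenyl]-2,5-dihydrofuran-3-yl]-4-methylidenenon-7-enoate (cyclisation precursor)
Conditions: Pd2(dba)3 (cat.), AsPh3, CuI (cat.), NMP, 45 °C
Reagents that add atoms: none
Why: Stille coupling of the alkenyl iodide with the α-stannyl vinyl sulfone, a known entry to 2-sulfonyl-1,3-dienes, joins C3a to C4 under neutral conditions, the weakly bound arsine ligand and copper iodide co-catalysis helping transmetalation of the hindered, electron-poor stannane.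

Step 17
Reactants: 24 tert-butyl (3R)-8-methyl-3-[(2S)-2-[(2-methyl-1,3-dioxolan-2-yl)methyl]-4-[1-(phenylsulfonyl)ethenyl]-2,5-dihydrofuran-3-yl]-4-methylidenenon-7-enoate
Product: 25 tert-butyl 2-[(1S,6S,7R)-6-methyl-1-[(2-methyl-1,3-dioxolan-2-yl)methyl]-6-(4-methylpent-3-en-1-yl)-4-(phenylsulfonyl)-1,3,4,5,6,7-hexahydroisobenzofuran-7-yl]acetate (both C4 epimers)
Conditions: Fe(acac)3 (0.5 equiv), PhSiH3, EtOH/HOCH2CH2OH (5:1), 60 °C, 0.01 M
Reagents that add atoms: none
Why: Proposed new method: the iron hydride formed from Fe(acac)3 and PhSiH3 transfers a hydrogen atom to the terminal CH2 of the 1,1-disubstituted alkene, which turns that carbon into the C6 methyl and leaves a nucleophilic tertiary radical at C6; this radical adds to the electron-poor, unsubstituted C5 terminus of the 2-sulfonyl diene, and the sulfonyl-stabilised allyl radical (C4/C7a) is then reduced by divalent iron and protonated at C4 by ethanol. The closest known reaction type is the iron-hydride reductive olefin coupling (hydrogen-atom-transfer Giese addition) of 1,1-disubstituted alkenes to vinyl sulfones, and its use in an intramolecular mode on a dienyl sulfone is the extension. Ring A closes 6-endo-trig, since the alternative 5-exo attack at C4 would strike the sulfonyl-bearing carbon, give a primary radical and strain the ring across the C3a=C7a bond. C6 is set under control of the neighbouring C7 centre: in a chair-like transition state the C7 ester arm should lie pseudo-equatorial and the longer homoprenyl chain should take the equatorial site trans to it, so the new methyl ends cis to the arm, while C4 forms as both epimers, which is harmless because it becomes sp2 in step 18. The step needs hydrogen-atom transfer to the 1,1-disubstituted alkene and not to the trisubstituted alkene or the diene; the less hindered terminal methylene and the electron-poor character of the diene should secure this, and high dilution with ethylene glycol as co-solvent (which also protects the ketal) favours ring closure over simple reduction.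

Step 18
Reactants: 25 tert-butyl 2-[(1S,6S,7R)-6-methyl-1-[(2-methyl-1,3-dioxolan-2-yl)methyl]-6-(4-methylpent-3-en-1-yl)-4-(phenylsulfonyl)-1,3,4,5,6,7-hexahydroisobenzofuran-7-yl]acetate
Product: 26 tert-butyl 2-[(1S,6S,7R)-6-methyl-1-[(2-methyl-1,3-dioxolan-2-yl)methyl]-6-(4-methylpent-3-en-1-yl)-4-oxo-1,3,4,5,6,7-hexahydroisobenzofuran-7-yl]acetate
Conditions: LiN(iPr)2 (1.05 equiv), THF, −78 °C; then Me3SiOOSiMe3, −78 → 0 °C
Reagents that add atoms: bis(trimethylsilyl) peroxide, C[Si](C)(C)OO[Si](C)(C)C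
Why: Oxidative desulfonylation, in which the allylic sulfone (far more acidic than the ester) is deprotonated at C4 and trapped at −78 °C before the allyl anion can open ring B by vinylogous β-elimination, the carbanion being oxygenated at its α-carbon by the silyl peroxide and the α-silyloxy sulfone collapsing with loss of sulfinate to the C4 ketone conjugated with C3a=C7a, so that both C4 epimers converge.

Step 19
Reactants: 26 tert-butyl 2-[(1S,6S,7R)-6-methyl-1-[(2-methyl-1,3-dioxolan-2-yl)methyl]-6-(4-methylpent-3-en-1-yl)-4-oxo-1,3,4,5,6,7-hexahydroisobenzofuran-7-yl]acetate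
Product: 27 tert-butyl 2-[(1S,4S,6S,7R)-4-hydroxy-6-methyl-1-[(2-methyl-1,3-dioxolan-2-yl)methyl]-6-(4-methylpent-3-en-1-yl)-1,3,4,5,6,7-hexahydroisobenzofuran-7-yl]acetate
Conditions: (R)-Me-CBS oxazaborolidine [(R)-1-methyl-3,3-diphenyltetrahydro-1H,3H-pyrrolo[1,2-c][1,3,2]oxazaborole] (cat.), catecholborane, toluene, −78 → −40 °C
Reagents that add atoms: none
Why: Corey–Bakshi–Shibata 1,2-reduction of the enone, in which the alkene carbon C3a acts as the large and C5H2 as the small substituent so that the (R)-catalyst should give the 4S alcohol by reagent control, catecholborane leaving the alkenes, ester and ketal alone.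

Step 20
Reactants: 27 tert-butyl 2-[(1S,4S,6S,7R)-4-hydroxy-6-methyl-1-[(2-methyl-1,3-dioxolan-2-yl)methyl]-6-(4-methylpent-3-en-1-yl)-1,3,4,5,6,7-hexahydroisobenzofuran-7-yl]acetate
Product: 28 tert-butyl 2-[(1S,4S,6S,7R)-6-methyl-1-[(2-methyl-1,3-dioxolan-2-yl)methyl]-6-(4-methylpent-3-en-1-yl)-4-(triethylsilyloxy)-1,3,4,5,6,7-hexahydroisobenzofuran-7-yl]acetate
Conditions: Et3SiCl, imidazole, CH2Cl2, 0 °C → rt
Reagents that add atoms: chlorotriethylsilane, CC[Si](Cl)(CC)CC
Why: Silylation masks the secondary allylic alcohol during ester reduction, oxidation and enol acylation with a group that the final mild acid removes together with the ketal.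

Step 21
Reactants: 28 tert-butyl 2-[(1S,4S,6S,7R)-6-methyl-1-[(2-methyl-1,3-dioxolan-2-yl)methyl]-6-(4-methylpent-3-en-1-yl)-4-(triethylsilyloxy)-1,3,4,5,6,7-hexahydroisobenzofuran-7-yl]acetate
Product: 29 2-[(1S,4S,6S,7R)-6-methyl-1-[(2-methyl-1,3-dioxolan-2-yl)methyl]-6-(4-methylpent-3-en-1-yl)-4-(triethylsilyloxy)-1,3,4,5,6,7-hexahydroisobenzofuran-7-yl]ethan-1-ol
Conditions: LiAlH4, THF, 0 °C
Reagents that add atoms: none
Why: Full hydride reduction of the tert-butyl ester to the primary alcohol is chosen over a partial reduction because over-reduction then cannot spoil the step, and silyl ether, ketal and alkenes are inert.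

Step 22
Reactants: 29 2-[(1S,4S,6S,7R)-6-methyl-1-[(2-methyl-1,3-dioxolan-2-yl)methyl]-6-(4-methylpent-3-en-1-yl)-4-(triethylsilyloxy)-1,3,4,5,6,7-hexahydroisobenzofuran-7-yl]ethan-1-ol
Product: 30 2-[(1S,4S,6S,7R)-6-methyl-1-[(2-methyl-1,3-dioxolan-2-yl)methyl]-6-(4-methylpent-3-en-1-yl)-4-(triethylsilyloxy)-1,3,4,5,6,7-hexahydroisobenzofuran-7-yl]acetaldehyde
Conditions: Dess–Martin periodinane, pyridine, CH2Cl2, 0 °C
Reagents that add atoms: none
Why: Dess–Martin oxidation gives the aldehyde without acid or strong base, so the silyl ether, the ketal and the allylic C7 centre are safe.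

Step 23
Reactants: 31 3-methylbut-2-enoic acid (two molecules per molecule of product)
Product: 32 3-methylbut-2-enoic anhydride
Conditions: DCC (0.5 equiv with respect to 31), CH2Cl2, 0 °C → rt; filtration
Reagents that add atoms: 3-methylbut-2-enoic acid (the second molecule of 31, which supplies the second acyl group), CC(C)=CC(O)=O
Why: Carbodiimide dehydration, in which one molecule of the acid adds to DCC to give the O-acylisourea and a second molecule of the acid attacks its acyl carbon, gives the symmetrical anhydride and insoluble dicyclohexylurea without any base that could move the double bond out of conjugation.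

Step 24
Reactants: 30 2-[(1S,4S,6S,7R)-6-methyl-1-[(2-methyl-1,3-dioxolan-2-yl)methyl]-6-(4-methylpent-3-en-1-yl)-4-(triethylsilyloxy)-1,3,4,5,6,7-hexahydroisobenzofuran-7-yl]acetaldehyde; 32 3-methylbut-2-enoic anhydride
Product: 33 (E)-2-[(1S,4S,6S,7R)-6-methyl-1-[(2-methyl-1,3-dioxolan-2-yl)methyl]-6-(4-methylpent-3-en-1-yl)-4-(triethylsilyloxy)-1,3,4,5,6,7-hexahydroisobenzofuran-7-yl]ethenyl 3-methylbut-2-enoate
Conditions: Et3N, DMAP (cat.), toluene, rt → 60 °C
Reagents that add atoms: none
Why: Base-mediated O-acylation of the aldehyde (soft enolisation and acyl transfer from the acylpyridinium) gives the enol ester, and the E isomer should predominate because the bulky C7 substituent avoids a cis relationship with the acyloxy group, any Z isomer being removed by chromatography.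

Step 25
Reactants: 33 (E)-2-[(1S,4S,6S,7R)-6-methyl-1-[(2-methyl-1,3-dioxolan-2-yl)methyl]-6-(4-methylpent-3-en-1-yl)-4-(triethylsilyloxy)-1,3,4,5,6,7-hexahydroisobenzofuran-7-yl]ethenyl 3-methylbut-2-enoate
Product: 34 (E)-2-[(1S,4S,6S,7R)-4-hydroxy-6-methyl-6-(4-methylpent-3-en-1-yl)-1-(2-oxopropyl)-1,3,4,5,6,7-hexahydroisobenzofuran-7-yl]ethenyl 3-methylbut-2-enoate (CNP0260614.2)
Conditions: PPTS, acetone/H2O, 50 °C
Reagents that add atoms: water, O
Why: Mild acid-catalysed hydrolysis removes the dioxolane and the triethylsilyl ether in one operation, and the weakly acidic pyridinium salt should spare the enol ester, the allylic alcohol and the β-alkoxy ketone at C1.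

Compound list
1 | myrcene (7-methyl-3-methylideneocta-1,6-diene) | C=CC(=C)CCC=C(C)C | starting material
2 | (7-methyl-3-methylideneoct-6-en-1-yl)bis(3-methylbutan-2-yl)borane | CC(C)C(C)B(CCC(=C)CCC=C(C)C)C(C)C(C)C | intermediate
3 | 7-methyl-3-methylideneoct-6-en-1-ol | OCCC(=C)CCC=C(C)C | intermediate
4 | 7-methyl-3-methylideneoct-6-enal | O=CCC(=C)CCC=C(C)C | intermediate
5 | 7-methyl-3-methylideneoct-6-enoic acid | OC(=O)CC(=C)CCC=C(C)C | intermediate
6 | (4R)-4-benzyl-1,3-oxazolidin-2-one | O=C1N[C@H](Cc2ccccc2)CO1 | starting material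
7 | 7-methyl-3-methylideneoct-6-enoic pivalic anhydride | CC(C)(C)C(=O)OC(=O)CC(=C)CCC=C(C)C | intermediate
8 | (4R)-4-benzyl-3-(7-methyl-3-methylideneoct-6-enoyl)-1,3-oxazolidin-2-one | O=C1OC[C@@H](Cc2ccccc2)N1C(=O)CC(=C)CCC=C(C)C | intermediate
9 | tert-butyl bromoacetate | BrCC(=O)OC(C)(C)C | starting material
10 | tert-butyl (3R)-3-[(4R)-4-benzyl-2-oxo-1,3-oxazolidine-3-carbonyl]-8-methyl-4-methylidenenon-7-enoate | O=C1OC[C@@H](Cc2ccccc2)N1C(=O)[C@H](CC(=O)OC(C)(C)C)C(=C)CCC=C(C)C | intermediate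
11 | tert-butyl (3R)-3-(hydroxymethyl)-8-methyl-4-methylidenenon-7-enoate | OC[C@H](CC(=O)OC(C)(C)C)C(=C)CCC=C(C)C | intermediate
12 | tert-butyl (3R)-3-formyl-8-methyl-4-methylidenenon-7-enoate | O=C[C@H](CC(=O)OC(C)(C)C)C(=C)CCC=C(C)C | intermediate
13 | tert-butyl (3R)-3-ethynyl-8-methyl-4-methylidenenon-7-enoate | C#C[C@H](CC(=O)OC(C)(C)C)C(=C)CCC=C(C)C | intermediate
14 | tert-butyl (3R)-3-(3-hydroxyprop-1-yn-1-yl)-8-methyl-4-methylidenenon-7-enoate | OCC#C[C@H](CC(=O)OC(C)(C)C)C(=C)CCC=C(C)C | intermediate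
15 | tert-butyl (3R)-3-(3-bromoprop-1-yn-1-yl)-8-methyl-4-methylidenenon-7-enoate | BrCC#C[C@H](CC(=O)OC(C)(C)C)C(=C)CCC=C(C)C | intermediate
16 | ethyl 2-(2-methyl-1,3-dioxolan-2-yl)acetate | CCOC(=O)CC1(C)OCCO1 | starting material
17 | 2-(2-methyl-1,3-dioxolan-2-yl)acetaldehyde | O=CCC1(C)OCCO1 | intermediate
18 | tert-butyl (3R)-3-[4-hydroxy-5-(2-methyl-1,3-dioxolan-2-yl)penta-1,2-dien-3-yl]-8-methyl-4-methylidenenon-7-enoate (carbinol epimers) | CC1(OCCO1)CC(O)C(=C=C)[C@H](CC(=O)OC(C)(C)C)C(=C)CCC=C(C)C | intermediate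
19 | tert-butyl (3R)-8-methyl-3-[5-(2-methyl-1,3-dioxolan-2-yl)-4-oxopenta-1,2-dien-3-yl]-4-methylidenenon-7-enoate | CC1(OCCO1)CC(=O)C(=C=C)[C@H](CC(=O)OC(C)(C)C)C(=C)CCC=C(C)C | intermediate
20 | tert-butyl (3R)-3-[(4S)-4-hydroxy-5-(2-methyl-1,3-dioxolan-2-yl)penta-1,2-dien-3-yl]-8-methyl-4-methylidenenon-7-enoate | CC1(OCCO1)C[C@H](O)C(=C=C)[C@H](CC(=O)OC(C)(C)C)C(=C)CCC=C(C)C | intermediate
21 | tert-butyl (3R)-3-[(2S)-4-iodo-2-[(2-methyl-1,3-dioxolan-2-yl)methyl]-2,5-dihydrofuran-3-yl]-8-methyl-4-methylidenenon-7-enoate | CC1(OCCO1)C[C@@H]2OCC(I)=C2[C@H](CC(=O)OC(C)(C)C)C(=C)CCC=C(C)C | intermediate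
22 | phenyl vinyl sulfone | C=CS(=O)(=O)c1ccccc1 | starting material
23 | tributyl[1-(phenylsulfonyl)ethenyl]stannane | CCCC[Sn](CCCC)(CCCC)C(=C)S(=O)(=O)c1ccccc1 | intermediate
24 | tert-butyl (3R)-8-methyl-3-[(2S)-2-[(2-methyl-1,3-dioxolan-2-yl)methyl]-4-[1-(phenylsulfonyl)ethenyl]-2,5-dihydrofuran-3-yl]-4-methylidenenon-7-enoate | CC1(OCCO1)C[C@@H]2OCC(C(=C)S(=O)(=O)c3ccccc3)=C2[C@H](CC(=O)OC(C)(C)C)C(=C)CCC=C(C)C | intermediate
25 | tert-butyl 2-[(1S,6S,7R)-6-methyl-1-[(2-methyl-1,3-dioxolan-2-yl)methyl]-6-(4-methylpent-3-en-1-yl)-4-(phenylsulfonyl)-1,3,4,5,6,7-hexahydroisobenzofuran-7-yl]acetate (C4 epimers) | CC1(OCCO1)C[C@@H]2OCC3=C2[C@H](CC(=O)OC(C)(C)C)[C@@](C)(CCC=C(C)C)CC3S(=O)(=O)c4ccccc4 | intermediate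
26 | tert-butyl 2-[(1S,6S,7R)-6-methyl-1-[(2-methyl-1,3-dioxolan-2-yl)methyl]-6-(4-methylpent-3-en-1-yl)-4-oxo-1,3,4,5,6,7-hexahydroisobenzofuran-7-yl]acetate | CC1(OCCO1)C[C@@H]2OCC3=C2[C@H](CC(=O)OC(C)(C)C)[C@@](C)(CCC=C(C)C)CC3=O | intermediate
27 | tert-butyl 2-[(1S,4S,6S,7R)-4-hydroxy-6-methyl-1-[(2-methyl-1,3-dioxolan-2-yl)methyl]-6-(4-methylpent-3-en-1-yl)-1,3,4,5,6,7-hexahydroisobenzofuran-7-yl]acetate | CC1(OCCO1)C[C@@H]2OCC3=C2[C@H](CC(=O)OC(C)(C)C)[C@@](C)(CCC=C(C)C)C[C@@H]3O | intermediate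
28 | tert-butyl 2-[(1S,4S,6S,7R)-6-methyl-1-[(2-methyl-1,3-dioxolan-2-yl)methyl]-6-(4-methylpent-3-en-1-yl)-4-(triethylsilyloxy)-1,3,4,5,6,7-hexahydroisobenzofuran-7-yl]acetate | CC1(OCCO1)C[C@@H]2OCC3=C2[C@H](CC(=O)OC(C)(C)C)[C@@](C)(CCC=C(C)C)C[C@@H]3O[Si](CC)(CC)CC | intermediate
29 | 2-[(1S,4S,6S,7R)-6-methyl-1-[(2-methyl-1,3-dioxolan-2-yl)methyl]-6-(4-methylpent-3-en-1-yl)-4-(triethylsilyloxy)-1,3,4,5,6,7-hexahydroisobenzofuran-7-yl]ethan-1-ol | CC1(OCCO1)C[C@@H]2OCC3=C2[C@H](CCO)[C@@](C)(CCC=C(C)C)C[C@@H]3O[Si](CC)(CC)CC | intermediate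
30 | 2-[(1S,4S,6S,7R)-6-methyl-1-[(2-methyl-1,3-dioxolan-2-yl)methyl]-6-(4-methylpent-3-en-1-yl)-4-(triethylsilyloxy)-1,3,4,5,6,7-hexahydroisobenzofuran-7-yl]acetaldehyde | CC1(OCCO1)C[C@@H]2OCC3=C2[C@H](CC=O)[C@@](C)(CCC=C(C)C)C[C@@H]3O[Si](CC)(CC)CC | intermediate
31 | 3-methylbut-2-enoic acid | CC(C)=CC(O)=O | starting material
32 | 3-methylbut-2-enoic anhydride | CC(C)=CC(=O)OC(=O)C=C(C)C | intermediate
33 | (E)-2-[(1S,4S,6S,7R)-6-methyl-1-[(2-methyl-1,3-dioxolan-2-yl)methyl]-6-(4-methylpent-3-en-1-yl)-4-(triethylsilyloxy)-1,3,4,5,6,7-hexahydroisobenzofuran-7-yl]ethenyl 3-methylbut-2-enoate | CC1(OCCO1)C[C@@H]2OCC3=C2[C@H](/C=C/OC(=O)C=C(C)C)[C@@](C)(CCC=C(C)C)C[C@@H]3O[Si](CC)(CC)CC | intermediate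
34 | (E)-2-[(1S,4S,6S,7R)-4-hydroxy-6-methyl-6-(4-methylpent-3-en-1-yl)-1-(2-oxopropyl)-1,3,4,5,6,7-hexahydroisobenzofuran-7-yl]ethenyl 3-methylbut-2-enoate (CNP0260614.2) | CC(=O)C[C@@H]1OCC2=C1[C@H](/C=C/OC(=O)C=C(C)C)[C@@](C)(CCC=C(C)C)C[C@@H]2O | target

Total step count: 25. Longest linear sequence: 22 steps (steps 1–9, 11–14, 16–22, 24 and 25); steps 10, 15 and 23 prepare the side components 17, 23 and 32.

Steps most likely to fail

Step 17 (bears the label). What may go wrong: hydrogen-atom transfer to the trisubstituted alkene or to the diene instead of the C6 methylene, reduction of the C6 radical before it reaches C5, and poor facial selectivity at the radical centre (methyl trans to the arm). The fallback uses known chemistry, sets out from iodide 21 and returns at enone 26. An intermolecular iron-hydride reductive olefin coupling of the 1,1-disubstituted alkene of 21 with acrolein (Fe(acac)3, PhSiH3, EtOH/ethylene glycol; a known hydrogen-atom-transfer Giese addition) would form the C5–C6 bond first and give the C6-quaternary aldehyde tert-butyl (3R,4S)-3-[(2S)-4-iodo-2-[(2-methyl-1,3-dioxolan-2-yl)methyl]-2,5-dihydrofuran-3-yl]-4,8-dimethyl-4-(3-oxopropyl)non-7-enoate F1. An intramolecular Nozaki–Hiyama–Kishi reaction (CrCl2, NiCl2 cat., DMF) between the C3a iodide and the aldehyde would then close ring A at C3a–C4 and give the allylic alcohol tert-butyl 2-[(1S,6S,7R)-4-hydroxy-6-methyl-1-[(2-methyl-1,3-dioxolan-2-yl)methyl]-6-(4-methylpent-3-en-1-yl)-1,3,4,5,6,7-hexahydroisobenzofuran-7-yl]acetate F2 as C4 epimers, and Dess–Martin oxidation of it gives 26. In this variant C6 is formed in an open chain, so its epimer may have to be removed at the alcohol stage.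

Step 16. What may go wrong: slow transmetalation of the hindered, electron-poor stannane at the tetrasubstituted iodide, protodestannylation and homocoupling. The fallback sets out from iodide 21 and returns at 24. Stille coupling with tributyl(1-ethoxyvinyl)stannane should give the enol ether tert-butyl (3R)-3-[(2S)-4-(1-ethoxyethenyl)-2-[(2-methyl-1,3-dioxolan-2-yl)methyl]-2,5-dihydrofuran-3-yl]-8-methyl-4-methylidenenon-7-enoate F3. Short treatment with dilute aqueous HCl in THF at 0 °C, which hydrolyses an enol ether much faster than a dioxolane, gives the methyl ketone tert-butyl (3R)-3-[(2S)-4-acetyl-2-[(2-methyl-1,3-dioxolan-2-yl)methyl]-2,5-dihydrofuran-3-yl]-8-methyl-4-methylidenenon-7-enoate F4. Kinetic deprotonation at the methyl group (KN(SiMe3)2, THF, −78 °C) and trapping with PhNTf2 gives the dienyl triflate tert-butyl (3R)-8-methyl-3-[(2S)-2-[(2-methyl-1,3-dioxolan-2-yl)methyl]-4-[1-(trifluoromethylsulfonyloxy)ethenyl]-2,5-dihydrofuran-3-yl]-4-methylidenenon-7-enoate F5, and palladium-catalysed sulfinate coupling with PhSO2Na (Pd2(dba)3, Xantphos, toluene, 80 °C) gives 24.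

Step 24. What may go wrong: poor E/Z control in the enol acylation and γ-deprotonation of the acyl donor (vinylketene formation) that leads to a deconjugated ester. The stereospecific fallback sets out from aldehyde 30 and returns at 33. Aldehyde 30 is converted with C4F9SO2F and phosphazene base P2-Et in DMF into the enol nonaflate 2-[(1S,4S,6S,7R)-6-methyl-1-[(2-methyl-1,3-dioxolan-2-yl)methyl]-6-(4-methylpent-3-en-1-yl)-4-(triethylsilyloxy)-1,3,4,5,6,7-hexahydroisobenzofuran-7-yl]ethenyl nonafluorobutane-1-sulfonate F6, which eliminates in the same flask to the terminal alkyne (1S,4S,6S,7S)-7-ethynyl-6-methyl-1-[(2-methyl-1,3-dioxolan-2-yl)methyl]-6-(4-methylpent-3-en-1-yl)-4-(triethylsilyloxy)-1,3,4,5,6,7-hexahydroisobenzofuran F7; the spatial arrangement at C7 is unchanged and the 7S label only reflects the higher priority of the ethynyl group. Zirconium-catalysed syn-hydroboration (pinacolborane, Cp2Zr(H)Cl cat.) gives the (E)-alkenyl pinacolboronate 2-[(E)-2-[(1S,4S,6S,7R)-6-methyl-1-[(2-methyl-1,3-dioxolan-2-yl)methyl]-6-(4-methylpent-3-en-1-yl)-4-(triethylsilyloxy)-1,3,4,5,6,7-hexahydroisobenzofuran-7-yl]ethenyl]-4,4,5,5-tetramethyl-1,3,2-dioxaborolane F8, and brief treatment with KHF2 in MeCN/H2O at 0 °C gives the potassium (E)-alkenyltrifluoroborate F9. Copper-catalysed oxidative C–O coupling of this salt with acid 31 (CuBr cat., DMAP, 4 Å sieves, O2, CH2Cl2; Chan–Lam type) gives 33 with retention of the E geometry.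

Further compounds
F1 | step 17 | tert-butyl (3R,4S)-3-[(2S)-4-iodo-2-[(2-methyl-1,3-dioxolan-2-yl)methyl]-2,5-dihydrofuran-3-yl]-4,8-dimethyl-4-(3-oxopropyl)non-7-enoate | CC1(OCCO1)C[C@@H]2OCC(I)=C2[C@H](CC(=O)OC(C)(C)C)[C@@](C)(CCC=C(C)C)CCC=O
F2 | step 17 | tert-butyl 2-[(1S,6S,7R)-4-hydroxy-6-methyl-1-[(2-methyl-1,3-dioxolan-2-yl)methyl]-6-(4-methylpent-3-en-1-yl)-1,3,4,5,6,7-hexahydroisobenzofuran-7-yl]acetate (C4 epimers) | CC1(OCCO1)C[C@@H]2OCC3=C2[C@H](CC(=O)OC(C)(C)C)[C@@](C)(CCC=C(C)C)CC3O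
F3 | step 16 | tert-butyl (3R)-3-[(2S)-4-(1-ethoxyethenyl)-2-[(2-methyl-1,3-dioxolan-2-yl)methyl]-2,5-dihydrofuran-3-yl]-8-methyl-4-methylidenenon-7-enoate | CC1(OCCO1)C[C@@H]2OCC(C(=C)OCC)=C2[C@H](CC(=O)OC(C)(C)C)C(=C)CCC=C(C)C
F4 | step 16 | tert-butyl (3R)-3-[(2S)-4-acetyl-2-[(2-methyl-1,3-dioxolan-2-yl)methyl]-2,5-dihydrofuran-3-yl]-8-methyl-4-methylidenenon-7-enoate | CC1(OCCO1)C[C@@H]2OCC(C(C)=O)=C2[C@H](CC(=O)OC(C)(C)C)C(=C)CCC=C(C)C
F5 | step 16 | tert-butyl (3R)-8-methyl-3-[(2S)-2-[(2-methyl-1,3-dioxolan-2-yl)methyl]-4-[1-(trifluoromethylsulfonyloxy)ethenyl]-2,5-dihydrofuran-3-yl]-4-methylidenenon-7-enoate | CC1(OCCO1)C[C@@H]2OCC(C(=C)OS(=O)(=O)C(F)(F)F)=C2[C@H](CC(=O)OC(C)(C)C)C(=C)CCC=C(C)C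
F6 | step 24 | 2-[(1S,4S,6S,7R)-6-methyl-1-[(2-methyl-1,3-dioxolan-2-yl)methyl]-6-(4-methylpent-3-en-1-yl)-4-(triethylsilyloxy)-1,3,4,5,6,7-hexahydroisobenzofuran-7-yl]ethenyl nonafluorobutane-1-sulfonate (E/Z mixture) | CC1(OCCO1)C[C@@H]2OCC3=C2[C@H](C=COS(=O)(=O)C(F)(F)C(F)(F)C(F)(F)C(F)(F)F)[C@@](C)(CCC=C(C)C)C[C@@H]3O[Si](CC)(CC)CC
F7 | step 24 | (1S,4S,6S,7S)-7-ethynyl-6-methyl-1-[(2-methyl-1,3-dioxolan-2-yl)methyl]-6-(4-methylpent-3-en-1-yl)-4-(triethylsilyloxy)-1,3,4,5,6,7-hexahydroisobenzofuran | CC1(OCCO1)C[C@@H]2OCC3=C2[C@H](C#C)[C@@](C)(CCC=C(C)C)C[C@@H]3O[Si](CC)(CC)CC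
F8 | step 24 | 2-[(E)-2-[(1S,4S,6S,7R)-6-methyl-1-[(2-methyl-1,3-dioxolan-2-yl)methyl]-6-(4-methylpent-3-en-1-yl)-4-(triethylsilyloxy)-1,3,4,5,6,7-hexahydroisobenzofuran-7-yl]ethenyl]-4,4,5,5-tetramethyl-1,3,2-dioxaborolane | CC1(OCCO1)C[C@@H]2OCC3=C2[C@H](/C=C/B4OC(C)(C)C(C)(C)O4)[C@@](C)(CCC=C(C)C)C[C@@H]3O[Si](CC)(CC)CC
F9 | step 24 | potassium trifluoro[(E)-2-[(1S,4S,6S,7R)-6-methyl-1-[(2-methyl-1,3-dioxolan-2-yl)methyl]-6-(4-methylpent-3-en-1-yl)-4-(triethylsilyloxy)-1,3,4,5,6,7-hexahydroisobenzofuran-7-yl]ethenyl]borate | [K+].CC1(OCCO1)C[C@@H]2OCC3=C2[C@H](/C=C/[B-](F)(F)F)[C@@](C)(CCC=C(C)C)C[C@@H]3O[Si](CC)(CC)CC
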